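A direct plan would start from (S)-4-hydroxycyclopent-2-en-1-one A1 and add the homoprenyl chain and the angular methyl group to this enone A1 by two conjugate additions, then add an acetylide and close ring B by a carbonyl-ene reaction to the ethynyl hydrindanone A2.
It would then esterify O6, oxidise the isopropenyl group to the methyl acrylate, and only at the end turn the five-membered ring into ring A by a gold-catalysed 1,2-alkyl shift of the 1-ethynylcyclopentanol A3 to the methylene decalinone A4, followed by reduction and desilylation.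
Weak point 1, the ring expansion A3 → A4: this alkynyl-carbinol shift is known for strained three- and four-membered carbinols only. On a cyclopentanol it lacks that driving force, must also select the more substituted migrating carbon, and comes fifteen steps deep with the whole molecule at stake.
Weak point 2, the C1 oxygen: it would be silylated, desilylated, oxidised to the ketone and reduced back, four operations that build nothing; the carbinol centre made by the acetylide addition is destroyed again.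
Weak point 3, the acrylate: the isopropenyl group left by the ene reaction would need allylic oxidation, Pinnick oxidation and methylation late, beside a terminal alkyne, an acrylate ester and free alcohols.

**Retrosynthetic overview**
The key disconnection is the C5–C10 bond of ring A (eudesmane numbering: C1 and C3 carry OH, C4=C15 is the methylene, C10 is the quaternary carbon). It is made by an epoxide-opening cation–olefin cyclisation of an acyclic chain that ends in an allylsilane and already holds all fifteen core carbons and the C12 methyl ester.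
One Shi epoxidation sets the two epoxide centres; the cyclisation relays them to C1, C10 and C5 in one event and leaves the C4=C15 methylene regiospecifically.
Ring B closes second, through C6–C7, by an intramolecular Hosomi–Sakurai allylation of the C6 aldehyde with a 2-(silylmethyl)enoate, which gives the 6α-hydroxy-7β-acrylate directly.
Ring order is A, then B: there is no five-membered ring, no ring expansion, no redox detour at C1 and no late oxidation of an isopropenyl group. C3–OH comes last by allylic oxidation and Luche reduction.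

Key step: step 8

Assumption: the olefination of step 4 is drawn as its expected major (2Z) isomer; either alkene isomer should serve, because this geometry is lost in step 10.

**Step 1**
Reactants: 1 pent-4-ynal; 2 prop-1-en-2-ylmagnesium bromide
Product: 3 2-methylhept-1-en-6-yn-3-ol (racemic)
Conditions: THF, −78 °C; aq. NH4Cl
Reagents that add atoms: none
Why: Grignard 1,2-addition to the aldehyde, faster at −78 °C than deprotonation of the alkyne; the carbinol centre is left racemic because step 2 consumes it.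

**Step 2**
Reactants: 3 2-methylhept-1-en-6-yn-3-ol
Product: 4 ethyl (4E)-4-methylnon-4-en-8-ynoate
Conditions: MeC(OEt)3 (5 equiv), EtCO2H (cat.), 140 °C, EtOH distilled off
Reagents that add atoms: triethyl orthoacetate, CC(OCC)(OCC)OCC
Why: Johnson–Claisen rearrangement through a chair with the butynyl group equatorial should give the (E)-trisubstituted C1=C10 alkene and bring in C7 and C8.

**Step 3**
Reactants: 5 trimethyl phosphonoacetate; 6 (iodomethyl)trimethylsilane
Product: 7 methyl 2-(dimethoxyphosphoryl)-3-(trimethylsilyl)propanoate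
Conditions: NaH, DME, 0 → 60 °C
Reagents that add atoms: none
Why: SN2 C-alkylation of the phosphonoacetate anion gives the reagent that carries C11, C12 and the silylated C13.

**Step 4**
Reactants: 4 ethyl (4E)-4-methylnon-4-en-8-ynoate; 7 methyl 2-(dimethoxyphosphoryl)-3-(trimethylsilyl)propanoate
Product: 9 methyl (2Z,6E)-6-methyl-2-[(trimethylsilyl)methyl]undeca-2,6-dien-10-ynoate, via enynal 8 (not isolated)
Conditions: i-Bu2AlH (1.05 equiv), CH2Cl2, −78 °C; then 7/NaH in THF, −78 °C → rt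
Reagents that add atoms: none
Why: One-pot half-reduction and Horner–Wadsworth–Emmons olefination; the aluminium hemiacetal releases the aldehyde to the phosphonate anion, which installs the 2-(silylmethyl)enoate (C7=C11, C12 ester, C13–Si) needed for ring B.

**Step 5**
Reactants: 9 methyl (2Z,6E)-6-methyl-2-[(trimethylsilyl)methyl]undeca-2,6-dien-10-ynoate
Product: 10 (2Z,6E,10Z)-12-methoxy-7-methyl-12-oxo-3,11-bis[(trimethylsilyl)methyl]dodeca-2,6,10-trienoic acid
Conditions: Me3SiCH2MgCl, CuBr·SMe2, Et2O/Me2S, −40 °C; 9, −25 → 0 °C; then CO2 (1 atm), HMPA, P(OEt)3 (cat.), −40 °C → rt; aq. citric acid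
Reagents that add atoms: (trimethylsilyl)methylmagnesium chloride, C[Si](C)(C)C[Mg]Cl; carbon dioxide, O=C=O
Why: Normant syn-carbocupration of the terminal alkyne puts CH2SiMe3 on C4 and copper on C5, and carboxylation with retention gives the (2Z) acid with C6 cis to the silylmethyl group; the hindered enoate should not be attacked by the organocopper reagent.

**Step 6**
Reactants: 10 (2Z,6E,10Z)-12-methoxy-7-methyl-12-oxo-3,11-bis[(trimethylsilyl)methyl]dodeca-2,6,10-trienoic acid
Product: 11 (2Z,6R,7R,10Z)-6,7-epoxy-12-methoxy-7-methyl-12-oxo-3,11-bis[(trimethylsilyl)methyl]dodeca-2,10-dienoic acid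
Conditions: Shi ketone from D-fructose (30 mol %), Oxone, K2CO3, Bu4NHSO4, MeCN/dimethoxymethane/aq. buffer (pH 10.5), 0 °C; careful acidification to pH 5
Reagents that add atoms: potassium peroxymonosulfate (Oxone), [K+].[O-]S(=O)(=O)OO
Why: Shi asymmetric epoxidation; the chiral dioxirane reacts only with the isolated trisubstituted alkene (the other two are conjugated to carboxyl groups), and its spiro transition state should give the (6R,7R)-epoxide, the only centres in the route set by a catalyst.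

**Step 7**
Reactants: 11 (2Z,6R,7R,10Z)-6,7-epoxy-12-methoxy-7-methyl-12-oxo-3,11-bis[(trimethylsilyl)methyl]dodeca-2,10-dienoic acid
Product: 14 methyl (2Z,6R,7R,10Z)-6,7-epoxy-6-methyl-12-[(triethylsilyl)oxy]-2,10-bis[(trimethylsilyl)methyl]dodeca-2,10-dienoate, via mixed anhydride 12 (not isolated), via epoxy alcohol 13 (not isolated)
Conditions: i-BuOCOCl, N-methylmorpholine, THF, −15 °C; NaBH4, H2O, 0 °C; crude 13, Et3SiCl, imidazole, CH2Cl2, 0 °C
Reagents that add atoms: chlorotriethylsilane, CC[Si](Cl)(CC)CC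
Why: Mixed-anhydride activation and borohydride reduction take only the acid to the allylic alcohol (methyl ester and epoxide untouched), which frees the allylsilane from conjugation; silylation masks C6–OH.

**Step 8**
Reactants: 14 methyl (2Z,6R,7R,10Z)-6,7-epoxy-6-methyl-12-[(triethylsilyl)oxy]-2,10-bis[(trimethylsilyl)methyl]dodeca-2,10-dienoate
Product: 16 methyl (2Z)-5-[(1R,2S,6R)-1-methyl-3-methylidene-6-[(triethylsilyl)oxy]-2-{[(triethylsilyl)oxy]methyl}cyclohexyl]-2-[(trimethylsilyl)methyl]pent-2-enoate, via cyclohexanol 15 (not isolated)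
Conditions: MeAlCl2 (1.5 equiv), CH2Cl2, −78 °C; Et3N/MeOH quench, aq. Rochelle salt; crude 15, Et3SiOTf, 2,6-lutidine, CH2Cl2, −40 → 0 °C
Reagents that add atoms: triethylsilyl trifluoromethanesulfonate, CC[Si](CC)(CC)OS(=O)(=O)C(F)(F)F
Why: The Lewis acid activates the epoxide, C5 of the allylsilane attacks the tertiary carbon C10 anti to the breaking C–O bond, and the β-silyl cation at C4 loses Me3Si to give only the exocyclic C4=C15 alkene; the closest known reaction type is the epoxide–allylsilane cyclisation to 3-hydroxy-6-methylenecyclohexanes (Stork–Eschenmoser stereochemistry). Ring A closes through a chair, endo with respect to both the epoxide and the alkene. C1 keeps the epoxide C–O bond (equatorial 1β-oxygen); C10 is formed with inversion of the (E)-derived epoxide carbon (methyl axial, C9 chain equatorial); C5 follows from the (Z)-allylsilane geometry (CH2O equatorial, H anti to the methyl). The step needs the electron-rich allylsilane to react while the second silane and the allylic silyl ether stay: the 2-(silylmethyl)enoate is deactivated by its ester and could only form a four- or five-membered ring, and the silyl ether is a poor leaving group at −78 °C. A concerted opening is required so that the C10 configuration is not lost, which the nucleophilic, unconjugated silane and the low temperature should secure. Silylation of the crude alcohol protects C1–OH for steps 9 to 13.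

**Step 9**
Reactants: 16 methyl (2Z)-5-[(1R,2S,6R)-1-methyl-3-methylidene-6-[(triethylsilyl)oxy]-2-{[(triethylsilyl)oxy]methyl}cyclohexyl]-2-[(trimethylsilyl)methyl]pent-2-enoate
Product: 17 methyl (2Z)-5-[(1R,2S,6R)-2-formyl-1-methyl-3-methylidene-6-[(triethylsilyl)oxy]cyclohexyl]-2-[(trimethylsilyl)methyl]pent-2-enoate
Conditions: (COCl)2, DMSO, CH2Cl2, −78 → −40 °C; Et3N, → 0 °C; used at once
Reagents that add atoms: none
Why: Under Swern conditions a primary triethylsilyl ether is cleaved and oxidised directly to the aldehyde while the hindered secondary one stays; the β,γ-unsaturated aldehyde is not stored, since C5 is epimerisable.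

**Step 10**
Reactants: 17 methyl (2Z)-5-[(1R,2S,6R)-2-formyl-1-methyl-3-methylidene-6-[(triethylsilyl)oxy]cyclohexyl]-2-[(trimethylsilyl)methyl]pent-2-enoate
Product: 18 methyl 2-[(1S,2S,4aR,5R,8aS)-1-hydroxy-4a-methyl-8-methylidene-5-[(triethylsilyl)oxy]decahydronaphthalen-2-yl]prop-2-enoate
Conditions: BF3·OEt2 (1.5 equiv), CH2Cl2, −78 °C; aq. NaHCO3 at −78 °C
Reagents that add atoms: none
Why: Intramolecular Hosomi–Sakurai allylation: C7 of the 2-(silylmethyl)enoate adds to the activated aldehyde with loss of Me3Si, closing ring B as a chair trans-fused to ring A and leaving the methyl acrylate on C7; the C6 oxygen must be equatorial (6α) because an axial one would be syn-diaxial to the C10 methyl, and the C11 unit should take the equatorial position anti to C5 (7β).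

**Step 11**
Reactants: 18 methyl 2-[(1S,2S,4aR,5R,8aS)-1-hydroxy-4a-methyl-8-methylidene-5-[(triethylsilyl)oxy]decahydronaphthalen-2-yl]prop-2-enoate
Product: 19 methyl 2-[(1S,2S,4aR,5R,8aS)-4a-methyl-8-methylidene-1-(prop-2-enoyloxy)-5-[(triethylsilyl)oxy]decahydronaphthalen-2-yl]prop-2-enoate
Conditions: acryloyl chloride, i-Pr2NEt, DMAP (cat.), CH2Cl2, −20 → 0 °C
Reagents that add atoms: acryloyl chloride, C=CC(Cl)=O
Why: O-acylation of the only free hydroxyl (C6–OH) with a small acyl chloride; acylation also rules out later lactonisation onto the C12 ester.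

**Step 12**
Reactants: 19 methyl 2-[(1S,2S,4aR,5R,8aS)-4a-methyl-8-methylidene-1-(prop-2-enoyloxy)-5-[(triethylsilyl)oxy]decahydronaphthalen-2-yl]prop-2-enoate
Product: 21 methyl 2-[(1S,2S,4aR,5R,8aR)-4a-methyl-8-methylidene-7-oxo-1-(prop-2-enoyloxy)-5-[(triethylsilyl)oxy]decahydronaphthalen-2-yl]prop-2-enoate, via allylic alcohol 20 (not isolated)
Conditions: SeO2 (0.5 equiv), t-BuOOH, CH2Cl2, rt; crude 20, Dess–Martin periodinane, NaHCO3, CH2Cl2, 0 °C
Reagents that add atoms: selenium dioxide, O=[Se]=O; tert-butyl hydroperoxide, CC(C)(C)OO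
Why: Riley allylic oxidation (ene reaction, then [2,3]-shift) attacks the ring CH2 (C3) of the exocyclic alkene in preference to the hindered methine C5 and leaves both electron-poor acrylates alone; the periodinane converges either C3 epimer and any enone to the methylene ketone.

**Step 13**
Reactants: 21 methyl 2-[(1S,2S,4aR,5R,8aR)-4a-methyl-8-methylidene-7-oxo-1-(prop-2-enoyloxy)-5-[(triethylsilyl)oxy]decahydronaphthalen-2-yl]prop-2-enoate
Product: 22 methyl 2-[(1S,2S,4aR,5R,7S,8aS)-7-hydroxy-4a-methyl-8-methylidene-1-(prop-2-enoyloxy)-5-[(triethylsilyl)oxy]decahydronaphthalen-2-yl]prop-2-enoate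
Conditions: NaBH4, CeCl3·7H2O, MeOH, −78 °C
Reagents that add atoms: none
Why: Luche 1,2-reduction; axial hydride delivery from the α face of the trans-decalin should give the equatorial 3β-allylic alcohol without conjugate reduction of the acrylates.

**Step 14**
Reactants: 22 methyl 2-[(1S,2S,4aR,5R,7S,8aS)-7-hydroxy-4a-methyl-8-methylidene-1-(prop-2-enoyloxy)-5-[(triethylsilyl)oxy]decahydronaphthalen-2-yl]prop-2-enoate
Product: 24 methyl 2-[(1S,2S,4aR,5R,7S,8aS)-5,7-dihydroxy-1-{[2-(hydroxymethyl)prop-2-enoyl]oxy}-4a-methyl-8-methylidenedecahydronaphthalen-2-yl]prop-2-enoate, via silyl ether 23 (not isolated)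
Conditions: aq. HCHO (37 %), DABCO, 1,4-dioxane/H2O, rt; then 1 M HCl, THF, 0 °C → rt
Reagents that add atoms: formaldehyde, C=O
Why: Morita–Baylis–Hillman hydroxymethylation occurs only at the unsubstituted acrylate (the C11 acrylate has no α-hydrogen), and dilute acid then removes the secondary triethylsilyl ether; no stereocentre is touched.

**Compound list**
1 | pent-4-ynal | C#CCCC=O | starting material
2 | prop-1-en-2-ylmagnesium bromide | C=C(C)[Mg]Br | starting material
3 | 2-methylhept-1-en-6-yn-3-ol (racemic) | C=C(C)C(O)CCC#C | intermediate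
4 | ethyl (4E)-4-methylnon-4-en-8-ynoate | CCOC(=O)CC/C(C)=C/CCC#C | intermediate
5 | trimethyl phosphonoacetate | COC(=O)CP(=O)(OC)OC | starting material
6 | (iodomethyl)trimethylsilane | C[Si](C)(C)CI | starting material
7 | methyl 2-(dimethoxyphosphoryl)-3-(trimethylsilyl)propanoate (racemic) | COC(=O)C(C[Si](C)(C)C)P(=O)(OC)OC | intermediate
8 | (4E)-4-methylnon-4-en-8-ynal | O=CCC/C(C)=C/CCC#C | intermediate
9 | methyl (2Z,6E)-6-methyl-2-[(trimethylsilyl)methyl]undeca-2,6-dien-10-ynoate | C[Si](C)(C)C/C(C(=O)OC)=C\CC/C(C)=C/CCC#C | intermediate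
10 | (2Z,6E,10Z)-12-methoxy-7-methyl-12-oxo-3,11-bis[(trimethylsilyl)methyl]dodeca-2,6,10-trienoic acid | C[Si](C)(C)C/C(C(=O)OC)=C\CC/C(C)=C/CC/C(C[Si](C)(C)C)=C/C(=O)O | intermediate
11 | (2Z,6R,7R,10Z)-6,7-epoxy-12-methoxy-7-methyl-12-oxo-3,11-bis[(trimethylsilyl)methyl]dodeca-2,10-dienoic acid | C[Si](C)(C)C/C(C(=O)OC)=C\CC[C@@]1(C)O[C@@H]1CC/C(C[Si](C)(C)C)=C/C(=O)O | intermediate
12 | (2Z,6R,7R,10Z)-6,7-epoxy-12-methoxy-7-methyl-12-oxo-3,11-bis[(trimethylsilyl)methyl]dodeca-2,10-dienoic 2-methylpropyl carbonic anhydride | C[Si](C)(C)C/C(C(=O)OC)=C\CC[C@@]1(C)O[C@@H]1CC/C(C[Si](C)(C)C)=C/C(=O)OC(=O)OCC(C)C | intermediate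
13 | methyl (2Z,6R,7R,10Z)-6,7-epoxy-12-hydroxy-6-methyl-2,10-bis[(trimethylsilyl)methyl]dodeca-2,10-dienoate | C[Si](C)(C)C/C(C(=O)OC)=C\CC[C@@]1(C)O[C@@H]1CC/C(C[Si](C)(C)C)=C/CO | intermediate
14 | methyl (2Z,6R,7R,10Z)-6,7-epoxy-6-methyl-12-[(triethylsilyl)oxy]-2,10-bis[(trimethylsilyl)methyl]dodeca-2,10-dienoate | C[Si](C)(C)C/C(C(=O)OC)=C\CC[C@@]1(C)O[C@@H]1CC/C(C[Si](C)(C)C)=C/CO[Si](CC)(CC)CC | intermediate
15 | methyl (2Z)-5-[(1R,2S,6R)-6-hydroxy-1-methyl-3-methylidene-2-{[(triethylsilyl)oxy]methyl}cyclohexyl]-2-[(trimethylsilyl)methyl]pent-2-enoate | CC[Si](CC)(CC)OC[C@H]1C(=C)CC[C@@H](O)[C@]1(C)CC/C=C(\C[Si](C)(C)C)C(=O)OC | intermediate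
16 | methyl (2Z)-5-[(1R,2S,6R)-1-methyl-3-methylidene-6-[(triethylsilyl)oxy]-2-{[(triethylsilyl)oxy]methyl}cyclohexyl]-2-[(trimethylsilyl)methyl]pent-2-enoate | CC[Si](CC)(CC)OC[C@H]1C(=C)CC[C@@H](O[Si](CC)(CC)CC)[C@]1(C)CC/C=C(\C[Si](C)(C)C)C(=O)OC | intermediate
17 | methyl (2Z)-5-[(1R,2S,6R)-2-formyl-1-methyl-3-methylidene-6-[(triethylsilyl)oxy]cyclohexyl]-2-[(trimethylsilyl)methyl]pent-2-enoate | O=C[C@H]1C(=C)CC[C@@H](O[Si](CC)(CC)CC)[C@]1(C)CC/C=C(\C[Si](C)(C)C)C(=O)OC | intermediate
18 | methyl 2-[(1S,2S,4aR,5R,8aS)-1-hydroxy-4a-methyl-8-methylidene-5-[(triethylsilyl)oxy]decahydronaphthalen-2-yl]prop-2-enoate | O[C@@H]1[C@H]2C(=C)CC[C@@H](O[Si](CC)(CC)CC)[C@]2(C)CC[C@H]1C(=C)C(=O)OC | intermediate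
19 | methyl 2-[(1S,2S,4aR,5R,8aS)-4a-methyl-8-methylidene-1-(prop-2-enoyloxy)-5-[(triethylsilyl)oxy]decahydronaphthalen-2-yl]prop-2-enoate | C=CC(=O)O[C@@H]1[C@H]2C(=C)CC[C@@H](O[Si](CC)(CC)CC)[C@]2(C)CC[C@H]1C(=C)C(=O)OC | intermediate
20 | methyl 2-[(1S,2S,4aR,5R,7R,8aS)-7-hydroxy-4a-methyl-8-methylidene-1-(prop-2-enoyloxy)-5-[(triethylsilyl)oxy]decahydronaphthalen-2-yl]prop-2-enoate (drawn as the 3α epimer) | C=CC(=O)O[C@@H]1[C@H]2C(=C)[C@H](O)C[C@@H](O[Si](CC)(CC)CC)[C@]2(C)CC[C@H]1C(=C)C(=O)OC | intermediate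
21 | methyl 2-[(1S,2S,4aR,5R,8aR)-4a-methyl-8-methylidene-7-oxo-1-(prop-2-enoyloxy)-5-[(triethylsilyl)oxy]decahydronaphthalen-2-yl]prop-2-enoate | C=CC(=O)O[C@@H]1[C@H]2C(=C)C(=O)C[C@@H](O[Si](CC)(CC)CC)[C@]2(C)CC[C@H]1C(=C)C(=O)OC | intermediate
22 | methyl 2-[(1S,2S,4aR,5R,7S,8aS)-7-hydroxy-4a-methyl-8-methylidene-1-(prop-2-enoyloxy)-5-[(triethylsilyl)oxy]decahydronaphthalen-2-yl]prop-2-enoate | C=CC(=O)O[C@@H]1[C@H]2C(=C)[C@@H](O)C[C@@H](O[Si](CC)(CC)CC)[C@]2(C)CC[C@H]1C(=C)C(=O)OC | intermediate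
23 | methyl 2-[(1S,2S,4aR,5R,7S,8aS)-7-hydroxy-1-{[2-(hydroxymethyl)prop-2-enoyl]oxy}-4a-methyl-8-methylidene-5-[(triethylsilyl)oxy]decahydronaphthalen-2-yl]prop-2-enoate | C=C(CO)C(=O)O[C@@H]1[C@H]2C(=C)[C@@H](O)C[C@@H](O[Si](CC)(CC)CC)[C@]2(C)CC[C@H]1C(=C)C(=O)OC | intermediate
24 | methyl 2-[(1S,2S,4aR,5R,7S,8aS)-5,7-dihydroxy-1-{[2-(hydroxymethyl)prop-2-enoyl]oxy}-4a-methyl-8-methylidenedecahydronaphthalen-2-yl]prop-2-enoate | C=C(CO)C(=O)O[C@@H]1[C@H]2C(=C)[C@@H](O)C[C@@H](O)[C@]2(C)CC[C@H]1C(=C)C(=O)OC | target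

**Step count and risks**
Total step count: 14. Longest linear sequence: 13 (steps 1, 2 and 4 to 14); step 3 makes the phosphonate.

Steps most likely to fail:

1. Step 8 (key cyclisation). The epoxide may open stepwise, which would lose the C10 configuration, or the allylic silyl ether next to the silane may ionise and eliminate to a diene. The fallback terminates with the ester-conjugated silane, a documented variant with no allylic leaving group. It sets out from epoxy acid 11. Allyl bromide and K2CO3 in DMF would give the allyl methyl diester F1. BF3·OEt2 in CH2Cl2 at −78 °C should close ring A through the α-carbon of the enoate to the cyclohexanol F2, which Et3SiOTf/2,6-lutidine converts to the silyl ether F3. Pd(PPh3)4 and morpholine would free the acid F4. i-BuOCOCl/N-methylmorpholine would give the mixed anhydride F5, and NaBH4 the primary alcohol F6. Dess–Martin periodinane brings the route back at aldehyde 17.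

2. Step 10 (ring B closure). Allyl transfer from the ester-deactivated silane may be slow, so that the aldehyde epimerises or conjugates, or the product may partly lactonise. The fallback uses fluoride to trigger an anionic allyl transfer and drives everything to the lactone. It sets out from aldehyde 17. Bu4NF in THF (0 °C → rt) would remove both silyl groups and give the diol ester F7, which TsOH (cat.) lactonises to the known 12,6α-olide reynosin F8. Et3SiOTf/2,6-lutidine would give its silyl ether F9. LiOH in THF/H2O would open the lactone to the hydroxy acid F10, and MeI in DMF on the carboxylate, without acidification, returns hydroxy ester 18.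

3. Step 5 (carbocupration and carboxylation). The weakly nucleophilic silylmethylcopper reagent may add incompletely, attack the enoate, or the alkenylcopper may carboxylate poorly. The fallback builds the same acid by hydroiodination and cross-coupling. It sets out from enyne 9. CuI (cat.), Cs2CO3 and CO2 in DMF would give the ynoic acid F11. NaI in AcOH at 70 °C should add HI anti to give the (Z)-3-iodo acid F12. Me3SiCH2ZnCl with Pd(PPh3)4 in THF would couple with retention and return acid 10.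

**Further compounds**
F1 | step 8 | 1-(prop-2-en-1-yl) 12-methyl (2Z,6R,7R,10Z)-6,7-epoxy-7-methyl-3,11-bis[(trimethylsilyl)methyl]dodeca-2,10-dienedioate | C[Si](C)(C)C/C(C(=O)OC)=C\CC[C@@]1(C)O[C@@H]1CC/C(C[Si](C)(C)C)=C/C(=O)OCC=C
F2 | step 8 | prop-2-en-1-yl (1S,2R,3R)-3-hydroxy-2-{(3Z)-5-methoxy-5-oxo-4-[(trimethylsilyl)methyl]pent-3-en-1-yl}-2-methyl-6-methylidenecyclohexane-1-carboxylate | C=CCOC(=O)[C@H]1C(=C)CC[C@@H](O)[C@]1(C)CC/C=C(\C[Si](C)(C)C)C(=O)OC
F3 | step 8 | prop-2-en-1-yl (1S,2R,3R)-2-{(3Z)-5-methoxy-5-oxo-4-[(trimethylsilyl)methyl]pent-3-en-1-yl}-2-methyl-6-methylidene-3-[(triethylsilyl)oxy]cyclohexane-1-carboxylate | C=CCOC(=O)[C@H]1C(=C)CC[C@@H](O[Si](CC)(CC)CC)[C@]1(C)CC/C=C(\C[Si](C)(C)C)C(=O)OC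
F4 | step 8 | (1S,2R,3R)-2-{(3Z)-5-methoxy-5-oxo-4-[(trimethylsilyl)methyl]pent-3-en-1-yl}-2-methyl-6-methylidene-3-[(triethylsilyl)oxy]cyclohexane-1-carboxylic acid | OC(=O)[C@H]1C(=C)CC[C@@H](O[Si](CC)(CC)CC)[C@]1(C)CC/C=C(\C[Si](C)(C)C)C(=O)OC
F5 | step 8 | (1S,2R,3R)-2-{(3Z)-5-methoxy-5-oxo-4-[(trimethylsilyl)methyl]pent-3-en-1-yl}-2-methyl-6-methylidene-3-[(triethylsilyl)oxy]cyclohexane-1-carboxylic 2-methylpropyl carbonic anhydride | CC(C)COC(=O)OC(=O)[C@H]1C(=C)CC[C@@H](O[Si](CC)(CC)CC)[C@]1(C)CC/C=C(\C[Si](C)(C)C)C(=O)OC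
F6 | step 8 | methyl (2Z)-5-[(1R,2S,6R)-2-(hydroxymethyl)-1-methyl-3-methylidene-6-[(triethylsilyl)oxy]cyclohexyl]-2-[(trimethylsilyl)methyl]pent-2-enoate | OC[C@H]1C(=C)CC[C@@H](O[Si](CC)(CC)CC)[C@]1(C)CC/C=C(\C[Si](C)(C)C)C(=O)OC
F7 | step 10 | methyl 2-[(1S,2S,4aR,5R,8aS)-1,5-dihydroxy-4a-methyl-8-methylidenedecahydronaphthalen-2-yl]prop-2-enoate | O[C@@H]1[C@H]2C(=C)CC[C@@H](O)[C@]2(C)CC[C@H]1C(=C)C(=O)OC
F8 | step 10 | (3aS,5aR,6R,9aS,9bS)-6-hydroxy-5a-methyl-3,9-dimethylidenedecahydronaphtho[1,2-b]furan-2(3H)-one (reynosin) | C=C1C(=O)O[C@@H]2[C@H]3C(=C)CC[C@@H](O)[C@]3(C)CC[C@@H]12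
F9 | step 10 | (3aS,5aR,6R,9aS,9bS)-5a-methyl-3,9-dimethylidene-6-[(triethylsilyl)oxy]decahydronaphtho[1,2-b]furan-2(3H)-one | C=C1C(=O)O[C@@H]2[C@H]3C(=C)CC[C@@H](O[Si](CC)(CC)CC)[C@]3(C)CC[C@@H]12
F10 | step 10 | 2-[(1S,2S,4aR,5R,8aS)-1-hydroxy-4a-methyl-8-methylidene-5-[(triethylsilyl)oxy]decahydronaphthalen-2-yl]prop-2-enoic acid | O[C@@H]1[C@H]2C(=C)CC[C@@H](O[Si](CC)(CC)CC)[C@]2(C)CC[C@H]1C(=C)C(=O)O
F11 | step 5 | (6E,10Z)-12-methoxy-7-methyl-12-oxo-11-[(trimethylsilyl)methyl]dodeca-6,10-dien-2-ynoic acid | C[Si](C)(C)C/C(C(=O)OC)=C\CC/C(C)=C/CCC#CC(=O)O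
F12 | step 5 | (2Z,6E,10Z)-3-iodo-12-methoxy-7-methyl-12-oxo-11-[(trimethylsilyl)methyl]dodeca-2,6,10-trienoic acid | C[Si](C)(C)C/C(C(=O)OC)=C\CC/C(C)=C/CC/C(I)=C/C(=O)O
A1 | direct plan | (S)-4-hydroxycyclopent-2-en-1-one | O=C1C=C[C@@H](O)C1
A2 | direct plan | (3S,3aS,4S,5S,7aR)-3-ethynyl-3,4-dihydroxy-7a-methyl-5-(prop-1-en-2-yl)octahydro-1H-inden-1-one | O[C@@H]1[C@H]2[C@](O)(C#C)CC(=O)[C@]2(C)CC[C@H]1C(C)=C
A3 | direct plan | methyl 2-[(1R,3S,3aS,4S,5S,7aR)-4-({2-[(tert-butyldimethylsilyloxy)methyl]prop-2-enoyl}oxy)-3-ethynyl-1,3-dihydroxy-7a-methyloctahydro-1H-inden-5-yl]prop-2-enoate | C=C(CO[Si](C)(C)C(C)(C)C)C(=O)O[C@@H]1[C@H]2[C@](O)(C#C)C[C@@H](O)[C@]2(C)CC[C@H]1C(=C)C(=O)OC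
A4 | direct plan | methyl 2-[(1S,2S,4aR,5R,8aR)-1-({2-[(tert-butyldimethylsilyloxy)methyl]prop-2-enoyl}oxy)-5-hydroxy-4a-methyl-8-methylidene-7-oxodecahydronaphthalen-2-yl]prop-2-enoate | C=C(CO[Si](C)(C)C(C)(C)C)C(=O)O[C@@H]1[C@H]2C(=C)C(=O)C[C@@H](O)[C@]2(C)CC[C@H]1C(=C)C(=O)OC
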